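**Plan**

- Carbons are numbered from the lactone carbonyl (C1) to the methyl (C26); the target is 5S,7R,9R,11R,15S, with the oxygens on C5, C7, C9 and C11 all syn.
- Cuts: C2=C3 (ring-closing metathesis) and O5–C1 (acrylate); C4–C5 (allylation); C6–C7, C7–C8 and C9–O together on silicon (CO becomes C7); C10–C11 (allylation); C11–C12 (hydroformylation, CO becomes C11); C14–C15 (allylation of dodecanal).
- Enabling feature: the all-syn C7/C9/C11 triol. An HSi(allyl)2 group on O11 reaches the C8=C9 alkene and closes two fused oxasilacyclopentanes, O11–Si–C9–C10–C11 and Si–C9–C8–C7–O7, which share the Si–C9 bond.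
- Forward: the chain grows from the C26 end (C15–C26, then C11, then C8–C10); the two silicon rings are closed and oxidised away to the triol; C5 is re-functionalised, C2–C4 and C1 are added, and the lactone ring closes last.
- Stereochemistry: C15, C11 and C5 come from reagent-controlled Brown allylations; C9 and C7 are relayed from C11 through the silicon tether and fixed by Tamao oxidation with retention.

Key step: step 7

Remark on the chemistry: the SMILES is read as 5S,7R,9R,11R,15S in the numbering above. (+)-Ipc2BOMe is the B-methoxydiisopinocampheylborane from (−)-α-pinene and (−)-Ipc2BOMe the one from (+)-α-pinene. Both are taken as commercial, as are dodecanal, allylmagnesium bromide solution, trichlorosilane, BIPHEPHOS, Rh(acac)(CO)2 and acryloyl chloride. TBS = tert-butyldimethylsilyl.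

**Route**

Step 1
Reactants: 1 dodecanal; 2 allylmagnesium bromide
Product: 4 (S)-pentadec-1-en-4-ol, via borinate 3 (not isolated)
Conditions: (+)-Ipc2BOMe, 2, Et2O, 0 °C → rt; then 1, −78 °C; then 3 M NaOH, 30% H2O2, rt
Reagents that add atoms: allylmagnesium bromide (2), C=CC[Mg]Br
Why: Brown allylation, in which the B-allyldiisopinocampheylborane formed in the flask from the (−)-α-pinene-derived borinate adds through a closed six-membered chair to the Re face of the unbranched aldehyde and so sets C15 as S, after which oxidative work-up frees the alcohol from borinate 3.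

Step 2
Reactants: 4 (S)-pentadec-1-en-4-ol
Product: 5 (S)-tert-butyldimethyl(pentadec-1-en-4-yloxy)silane
Conditions: TBSCl, imidazole, DMF, rt
Reagents that add atoms: tert-butyldimethylsilyl chloride, CC(C)(C)[Si](C)(C)Cl
Why: Imidazole-promoted silylation of an unhindered secondary alcohol masks O15 for the carbonylation, silane and ozone chemistry that follows and leaves C15 untouched.

Step 3
Reactants: 5 (S)-tert-butyldimethyl(pentadec-1-en-4-yloxy)silane
Product: 6 (S)-5-(tert-butyldimethylsilyloxy)hexadecanal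
Conditions: Rh(acac)(CO)2 (1 mol %), BIPHEPHOS (3 mol %), CO/H2 (1:1, 5 bar), toluene, 65 °C
Reagents that add atoms: carbon monoxide, [C-]#[O+]
Why: Linear-selective rhodium/bisphosphite hydroformylation of a terminal alkene, in which the bulky chelating ligand places rhodium on the terminal carbon so that CO enters as the C11 aldehyde while the silyl ether and C15 are unaffected.

Step 4
Reactants: 6 (S)-5-(tert-butyldimethylsilyloxy)hexadecanal; 2 allylmagnesium bromide
Product: 8 (4R,8S)-8-(tert-butyldimethylsilyloxy)nonadec-1-en-4-ol, via borinate 7 (not isolated)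
Conditions: (−)-Ipc2BOMe, 2, Et2O, 0 °C → rt; then 6, −78 °C; then 3 M NaOH, 30% H2O2, rt
Reagents that add atoms: allylmagnesium bromide (2), C=CC[Mg]Br
Why: Brown allylation with the enantiomeric, (+)-α-pinene-derived reagent, which attacks the Si face through the same closed chair and sets C11 as R under reagent control, the remote C15 centre having no influence.

Step 5
Reactants: 9 trichlorosilane; 2 allylmagnesium bromide
Product: 10 chlorodiallylsilane
Conditions: 2 (2.0 equiv), Et2O, −78 °C → rt; filtration under argon; fractional distillation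
Reagents that add atoms: allylmagnesium bromide (2), C=CC[Mg]Br
Why: Grignard substitution at silicon replaces two of the three Si–Cl bonds at low temperature while Si–H survives, and the diallyl compound is separated from mono- and triallyl silanes by distillation.

Step 6
Reactants: 8 (4R,8S)-8-(tert-butyldimethylsilyloxy)nonadec-1-en-4-ol; 10 chlorodiallylsilane
Product: 11 (4R,8S)-8-(tert-butyldimethylsilyloxy)-4-(diallylsilyloxy)nonadec-1-ene
Conditions: 10 (1.3 equiv), Et3N, DMAP (cat.), CH2Cl2, 0 °C → rt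
Reagents that add atoms: chlorodiallylsilane (10), C=CC[SiH](Cl)CC=C
Why: Amine-mediated O-silylation of the secondary C11 alcohol by the chlorohydrosilane, under which Si–H, the three alkenes and the TBS ether are inert.

Step 7
Reactants: 11 (4R,8S)-8-(tert-butyldimethylsilyloxy)-4-(diallylsilyloxy)nonadec-1-ene
Product: 13 (1S,3R,5R,7S)-1,7-diallyl-3-[(4S)-4-(tert-butyldimethylsilyloxy)pentadecyl]-2,8-dioxa-1-silabicyclo[3.3.0]octane, via formyl silacycle 12 (not isolated)
Conditions: Rh(acac)(CO)2 (3 mol %), CO (65 bar), benzene, 60 °C; concentrated and used crude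
Reagents that add atoms: carbon monoxide, [C-]#[O+]
Why: Rh(I) inserts into the Si–H bond of 11 and the silyl–rhodium adds across C8=C9 within the tether (Si to C9, Rh to C8), CO inserts into the C8–Rh bond and reductive elimination releases the C7 aldehyde 12, whose strained, Lewis-acidic silacycle then binds the carbonyl and passes one allyl group to C7 through a closed six-membered chair; this is the known rhodium-catalysed tandem intramolecular silylformylation–allylsilylation of homoallylic diallylsilyl ethers. Ring one (O11–Si–C9–C10–C11) closes in the 5-exo-trig mode at the silylmetalation, and ring two (Si–C9–C8–C7–O7) closes when the bound carbonyl oxygen becomes a covalent O7–Si bond as the allyl group departs, the two rings being cis-fused across Si–C9. C9 is set by C11, because the side chain sits pseudo-equatorial in the cyclic silylmetalation transition state and gives the cis-3,5-disubstituted silacycle, which is 1,3-syn after oxidation with retention. C7 is set by C9 through silicon, because the aldehyde is held on the face of ring one that carries C8, only the allyl group on that face can reach it, and its delivery gives the 1,3-syn C7/C9 relationship while the other allyl group stays on the convex face next to H9. The step needs silylformylation to outrun hydrosilylation and silicon to bond to the internal alkene carbon; the high CO pressure and the five-membered tether should secure both. The Si-bound allyl groups cannot be reached intramolecularly before the aldehyde exists, and the C15 silyl ether is a spectator.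

Step 8
Reactants: 13 (1S,3R,5R,7S)-1,7-diallyl-3-[(4S)-4-(tert-butyldimethylsilyloxy)pentadecyl]-2,8-dioxa-1-silabicyclo[3.3.0]octane
Product: 14 (4S,6R,8R,12S)-12-(tert-butyldimethylsilyloxy)tricos-1-ene-4,6,8-triol
Conditions: 30% H2O2, KF, KHCO3, THF/MeOH (1:1), 40 °C
Reagents that add atoms: hydrogen peroxide, OO
Why: Tamao–Fleming oxidation, in which hydroperoxide adds to the dialkoxy-activated silicon and C9 migrates from Si to O with retention, so the C9 hydroxyl appears syn to O7 and O11, solvolysis frees the three alcohols, the spectator allyl group leaves as allyl alcohol, and the bicarbonate-buffered fluoride should spare the secondary TBS ether.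

Step 9
Reactants: 14 (4S,6R,8R,12S)-12-(tert-butyldimethylsilyloxy)tricos-1-ene-4,6,8-triol
Product: 15 (4S,6R,8R,12S)-4,6,8,12-tetrakis(tert-butyldimethylsilyloxy)tricos-1-ene
Conditions: TBSOTf (4 equiv), 2,6-lutidine, CH2Cl2, −78 → 0 °C
Reagents that add atoms: tert-butyldimethylsilyl triflate, CC(C)(C)[Si](C)(C)OS(=O)(=O)C(F)(F)F
Why: Silyl triflate with 2,6-lutidine persilylates flanked secondary alcohols, and the excess would also recap O15 should any TBS have been lost in step 8.

Step 10
Reactants: 15 (4S,6R,8R,12S)-4,6,8,12-tetrakis(tert-butyldimethylsilyloxy)tricos-1-ene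
Product: 17 (3R,5R,7R,11S)-3,5,7,11-tetrakis(tert-butyldimethylsilyloxy)docosanal, via ozonide 16 (not isolated)
Conditions: O3, CH2Cl2, −78 °C; then PPh3, −78 °C → rt
Reagents that add atoms: ozone, [O-][O+]=O
Why: Ozonolysis with reductive work-up, in which cycloaddition to the only C=C bond gives ozonide 16 and triphenylphosphine reduces it to the C5 aldehyde with loss of the terminal carbon as formaldehyde, the silyl ethers being inert and the β-silyloxy aldehyde being used without delay.

Step 11
Reactants: 17 (3R,5R,7R,11S)-3,5,7,11-tetrakis(tert-butyldimethylsilyloxy)docosanal; 2 allylmagnesium bromide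
Product: 19 (4S,6S,8R,10R,14S)-6,8,10,14-tetrakis(tert-butyldimethylsilyloxy)pentacos-1-en-4-ol, via borinate 18 (not isolated)
Conditions: (−)-Ipc2BOMe, 2, Et2O, 0 °C → rt; then 17, −78 °C; then 3 M NaOH, 30% H2O2, 0 °C → rt
Reagents that add atoms: allylmagnesium bromide (2), C=CC[Mg]Br
Why: Brown allylation with the (+)-α-pinene-derived reagent, whose Si-face addition through the closed chair sets C5 as S, 1,3-syn to the C7 silyl ether, with reagent control expected to override the weak bias of the β-silyloxy group.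

Step 12
Reactants: 19 (4S,6S,8R,10R,14S)-6,8,10,14-tetrakis(tert-butyldimethylsilyloxy)pentacos-1-en-4-ol
Product: 20 (4S,6S,8R,10R,14S)-6,8,10,14-tetrakis(tert-butyldimethylsilyloxy)pentacos-1-en-4-yl acrylate
Conditions: acryloyl chloride, Et3N, DMAP (cat.), CH2Cl2, 0 °C
Reagents that add atoms: acryloyl chloride, C=CC(=O)Cl
Why: DMAP-catalysed acylation of the C5 alcohol with acryloyl chloride installs C1–C2 with retention at C5.

Step 13
Reactants: 20 (4S,6S,8R,10R,14S)-6,8,10,14-tetrakis(tert-butyldimethylsilyloxy)pentacos-1-en-4-yl acrylate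
Product: 21 (6S)-6-[(2S,4R,6R,10S)-2,4,6,10-tetrakis(tert-butyldimethylsilyloxy)henicosyl]-5,6-dihydro-2H-pyran-2-one
Conditions: Grubbs second-generation catalyst (5 mol %), CH2Cl2 (0.005 M), 40 °C
Reagents that add atoms: none
Why: Ring-closing metathesis with a ruthenium N-heterocyclic-carbene catalyst joins the acrylate and the terminal alkene as the C2=C3 bond of the six-membered unsaturated lactone (cis by ring size), driven by loss of ethylene at high dilution.

Step 14
Reactants: 21 (6S)-6-[(2S,4R,6R,10S)-2,4,6,10-tetrakis(tert-butyldimethylsilyloxy)henicosyl]-5,6-dihydro-2H-pyran-2-one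
Product: 22 (6S)-6-[(2R,4R,6R,10S)-2,4,6,10-tetrahydroxyhenicosyl]-5,6-dihydro-2H-pyran-2-one
Conditions: 48% aq. HF, MeCN/CH2Cl2, 0 °C → rt
Reagents that add atoms: none
Why: Acidic fluoride cleaves the four secondary TBS ethers in one operation without the basic conditions that would promote conjugate addition of O7 to C3 or opening of the lactone, and no stereocentre is touched.

**Compound list**

1 | dodecanal | CCCCCCCCCCCC=O | starting material
2 | allylmagnesium bromide | C=CC[Mg]Br | starting material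
3 | (S)-pentadec-1-en-4-yl bis[(+)-isopinocampheyl]borinate | CCCCCCCCCCC[C@H](OB([C@H]1C[C@H]2C[C@@H]([C@@H]1C)C2(C)C)[C@H]1C[C@H]2C[C@@H]([C@@H]1C)C2(C)C)CC=C | intermediate
4 | (S)-pentadec-1-en-4-ol | CCCCCCCCCCC[C@H](O)CC=C | intermediate
5 | (S)-tert-butyldimethyl(pentadec-1-en-4-yloxy)silane | CCCCCCCCCCC[C@H](O[Si](C)(C)C(C)(C)C)CC=C | intermediate
6 | (S)-5-(tert-butyldimethylsilyloxy)hexadecanal | CCCCCCCCCCC[C@H](O[Si](C)(C)C(C)(C)C)CCCC=O | intermediate
7 | (4R,8S)-8-(tert-butyldimethylsilyloxy)nonadec-1-en-4-yl bis[(−)-isopinocampheyl]borinate | CCCCCCCCCCC[C@H](O[Si](C)(C)C(C)(C)C)CCC[C@@H](OB([C@@H]1C[C@@H]2C[C@H]([C@H]1C)C2(C)C)[C@@H]1C[C@@H]2C[C@H]([C@H]1C)C2(C)C)CC=C | intermediate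
8 | (4R,8S)-8-(tert-butyldimethylsilyloxy)nonadec-1-en-4-ol | CCCCCCCCCCC[C@H](O[Si](C)(C)C(C)(C)C)CCC[C@@H](O)CC=C | intermediate
9 | trichlorosilane | Cl[SiH](Cl)Cl | starting material
10 | chlorodiallylsilane | C=CC[SiH](Cl)CC=C | intermediate
11 | (4R,8S)-8-(tert-butyldimethylsilyloxy)-4-(diallylsilyloxy)nonadec-1-ene | CCCCCCCCCCC[C@H](O[Si](C)(C)C(C)(C)C)CCC[C@@H](O[SiH](CC=C)CC=C)CC=C | intermediate
12 | 2-[(3R,5R)-2,2-diallyl-5-[(4S)-4-(tert-butyldimethylsilyloxy)pentadecyl]-1,2-oxasilolan-3-yl]acetaldehyde (ring substituents cis) | CCCCCCCCCCC[C@H](O[Si](C)(C)C(C)(C)C)CCC[C@@H]1C[C@H](CC=O)[Si](CC=C)(CC=C)O1 | intermediate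
13 | (1S,3R,5R,7S)-1,7-diallyl-3-[(4S)-4-(tert-butyldimethylsilyloxy)pentadecyl]-2,8-dioxa-1-silabicyclo[3.3.0]octane (cis-fused; H-5 and the Si-allyl group on the convex face, both carbon substituents on the opposite face) | CCCCCCCCCCC[C@H](O[Si](C)(C)C(C)(C)C)CCC[C@@H]1C[C@@H]2C[C@H](CC=C)O[Si@]2(CC=C)O1 | intermediate
14 | (4S,6R,8R,12S)-12-(tert-butyldimethylsilyloxy)tricos-1-ene-4,6,8-triol (all-syn triol) | CCCCCCCCCCC[C@H](O[Si](C)(C)C(C)(C)C)CCC[C@@H](O)C[C@@H](O)C[C@@H](O)CC=C | intermediate
15 | (4S,6R,8R,12S)-4,6,8,12-tetrakis(tert-butyldimethylsilyloxy)tricos-1-ene | CCCCCCCCCCC[C@H](O[Si](C)(C)C(C)(C)C)CCC[C@@H](O[Si](C)(C)C(C)(C)C)C[C@@H](O[Si](C)(C)C(C)(C)C)C[C@@H](O[Si](C)(C)C(C)(C)C)CC=C | intermediate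
16 | 3-[(2R,4R,6R,10S)-2,4,6,10-tetrakis(tert-butyldimethylsilyloxy)henicosyl]-1,2,4-trioxolane (ozonide, mixture at the ring carbon) | CCCCCCCCCCC[C@H](O[Si](C)(C)C(C)(C)C)CCC[C@@H](O[Si](C)(C)C(C)(C)C)C[C@@H](O[Si](C)(C)C(C)(C)C)C[C@@H](O[Si](C)(C)C(C)(C)C)CC1OCOO1 | intermediate
17 | (3R,5R,7R,11S)-3,5,7,11-tetrakis(tert-butyldimethylsilyloxy)docosanal | CCCCCCCCCCC[C@H](O[Si](C)(C)C(C)(C)C)CCC[C@@H](O[Si](C)(C)C(C)(C)C)C[C@@H](O[Si](C)(C)C(C)(C)C)C[C@@H](O[Si](C)(C)C(C)(C)C)CC=O | intermediate
18 | (4S,6S,8R,10R,14S)-6,8,10,14-tetrakis(tert-butyldimethylsilyloxy)pentacos-1-en-4-yl bis[(−)-isopinocampheyl]borinate | CCCCCCCCCCC[C@H](O[Si](C)(C)C(C)(C)C)CCC[C@@H](O[Si](C)(C)C(C)(C)C)C[C@@H](O[Si](C)(C)C(C)(C)C)C[C@@H](O[Si](C)(C)C(C)(C)C)C[C@@H](OB([C@@H]1C[C@@H]2C[C@H]([C@H]1C)C2(C)C)[C@@H]1C[C@@H]2C[C@H]([C@H]1C)C2(C)C)CC=C | intermediate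
19 | (4S,6S,8R,10R,14S)-6,8,10,14-tetrakis(tert-butyldimethylsilyloxy)pentacos-1-en-4-ol | CCCCCCCCCCC[C@H](O[Si](C)(C)C(C)(C)C)CCC[C@@H](O[Si](C)(C)C(C)(C)C)C[C@@H](O[Si](C)(C)C(C)(C)C)C[C@@H](O[Si](C)(C)C(C)(C)C)C[C@@H](O)CC=C | intermediate
20 | (4S,6S,8R,10R,14S)-6,8,10,14-tetrakis(tert-butyldimethylsilyloxy)pentacos-1-en-4-yl acrylate | CCCCCCCCCCC[C@H](O[Si](C)(C)C(C)(C)C)CCC[C@@H](O[Si](C)(C)C(C)(C)C)C[C@@H](O[Si](C)(C)C(C)(C)C)C[C@@H](O[Si](C)(C)C(C)(C)C)C[C@@H](OC(=O)C=C)CC=C | intermediate
21 | (6S)-6-[(2S,4R,6R,10S)-2,4,6,10-tetrakis(tert-butyldimethylsilyloxy)henicosyl]-5,6-dihydro-2H-pyran-2-one | CCCCCCCCCCC[C@H](O[Si](C)(C)C(C)(C)C)CCC[C@@H](O[Si](C)(C)C(C)(C)C)C[C@@H](O[Si](C)(C)C(C)(C)C)C[C@@H](O[Si](C)(C)C(C)(C)C)C[C@@H]1CC=CC(=O)O1 | intermediate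
22 | (6S)-6-[(2R,4R,6R,10S)-2,4,6,10-tetrahydroxyhenicosyl]-5,6-dihydro-2H-pyran-2-one | CCCCCCCCCCC[C@H](O)CCC[C@@H](O)C[C@@H](O)C[C@@H](O)C[C@@H]1CC=CC(=O)O1 | target

**Count and risks**

Total steps: 14. Longest linear sequence: 13 (steps 1–4 and 6–14, from dodecanal); step 5 is a one-step side branch.

Steps most likely to fail:

1. Step 7. Hydrosilylation of the alkene may compete with CO insertion, and the relay of configuration from C11 to C9 and then through silicon to C7 may leak on either face, giving diastereomeric triols after oxidation. Fallback: the triad is built one carbinol at a time under reagent control. Setting out from 8, silylation (TBSOTf, 2,6-lutidine) gives (4R,8S)-4,8-bis(tert-butyldimethylsilyloxy)nonadec-1-ene F1. Ozonolysis (O3; PPh3) gives (3R,7S)-3,7-bis(tert-butyldimethylsilyloxy)octadecanal F2. Brown allylation with the reagent from (−)-Ipc2BOMe and 2 gives (4S,6R,10S)-6,10-bis(tert-butyldimethylsilyloxy)henicos-1-en-4-ol F3, with C9 set 1,3-syn. Silylation gives (4S,6R,10S)-4,6,10-tris(tert-butyldimethylsilyloxy)henicos-1-ene F4, and a second ozonolysis gives (3R,5R,9S)-3,5,9-tris(tert-butyldimethylsilyloxy)icosanal F5. A second allylation with the same reagent gives (4S,6S,8R,12S)-6,8,12-tris(tert-butyldimethylsilyloxy)tricos-1-en-4-ol F6, and its silylation with TBSOTf returns to the route at 15.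

2. Step 3. Formyl insertion at the internal carbon (branched aldehyde) and migration of the double bond ahead of carbonylation would erode the supply of the linear C11 aldehyde. Fallback: setting out from 5, cross-metathesis with acrolein (Hoveyda–Grubbs second-generation catalyst, CH2Cl2, 40 °C) gives (S,E)-5-(tert-butyldimethylsilyloxy)hexadec-2-enal F7. Reduction of its conjugated C=C bond (H2, Pd/C, EtOAc, or Stryker's reagent) returns to the route at 6.

3. Step 14. While four silyl ethers are being removed, the freed O7 hydroxyl may add in conjugate fashion to C3, the lactone may open or translactonise, or desilylation may stall at partly protected stages. Fallback: the order of deprotection and ring closure is reversed. Setting out from 20, desilylation (HF·pyridine, THF/pyridine, 0 °C → rt) gives (4S,6R,8R,10R,14S)-6,8,10,14-tetrahydroxypentacos-1-en-4-yl acrylate F8. Ring-closing metathesis on this free tetraol (Hoveyda–Grubbs second-generation catalyst, CH2Cl2, 40 °C, high dilution) closes the lactone last and arrives at 22, so the unsaturated lactone never meets fluoride.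

**Further compounds**

F1 | step 7 | (4R,8S)-4,8-bis(tert-butyldimethylsilyloxy)nonadec-1-ene | CCCCCCCCCCC[C@H](O[Si](C)(C)C(C)(C)C)CCC[C@@H](O[Si](C)(C)C(C)(C)C)CC=C
F2 | step 7 | (3R,7S)-3,7-bis(tert-butyldimethylsilyloxy)octadecanal | CCCCCCCCCCC[C@H](O[Si](C)(C)C(C)(C)C)CCC[C@@H](O[Si](C)(C)C(C)(C)C)CC=O
F3 | step 7 | (4S,6R,10S)-6,10-bis(tert-butyldimethylsilyloxy)henicos-1-en-4-ol | CCCCCCCCCCC[C@H](O[Si](C)(C)C(C)(C)C)CCC[C@@H](O[Si](C)(C)C(C)(C)C)C[C@@H](O)CC=C
F4 | step 7 | (4S,6R,10S)-4,6,10-tris(tert-butyldimethylsilyloxy)henicos-1-ene | CCCCCCCCCCC[C@H](O[Si](C)(C)C(C)(C)C)CCC[C@@H](O[Si](C)(C)C(C)(C)C)C[C@@H](O[Si](C)(C)C(C)(C)C)CC=C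
F5 | step 7 | (3R,5R,9S)-3,5,9-tris(tert-butyldimethylsilyloxy)icosanal | CCCCCCCCCCC[C@H](O[Si](C)(C)C(C)(C)C)CCC[C@@H](O[Si](C)(C)C(C)(C)C)C[C@@H](O[Si](C)(C)C(C)(C)C)CC=O
F6 | step 7 | (4S,6S,8R,12S)-6,8,12-tris(tert-butyldimethylsilyloxy)tricos-1-en-4-ol | CCCCCCCCCCC[C@H](O[Si](C)(C)C(C)(C)C)CCC[C@@H](O[Si](C)(C)C(C)(C)C)C[C@@H](O[Si](C)(C)C(C)(C)C)C[C@@H](O)CC=C
F7 | step 3 | (S,E)-5-(tert-butyldimethylsilyloxy)hexadec-2-enal | CCCCCCCCCCC[C@H](O[Si](C)(C)C(C)(C)C)C/C=C/C=O
F8 | step 14 | (4S,6R,8R,10R,14S)-6,8,10,14-tetrahydroxypentacos-1-en-4-yl acrylate | CCCCCCCCCCC[C@H](O)CCC[C@@H](O)C[C@@H](O)C[C@@H](O)C[C@@H](OC(=O)C=C)CC=C
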